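## The problem

The target 14, 5-hydroxy-7-methoxy-2-(2,3,4,5-tetramethoxyphenyl)chromen-4-one, is a flavone. Ring A, a phloroglucinol-type benzene, is fused to the pyranone ring C through C4a and C8a, and ring B is attached to C2 by a single aryl–vinyl bond. There is no stereocentre, so every selectivity question is one of constitution. Ring C has to close as a 2-aryl chromone and not as the 3-aryl isomer, a coumarin or a five-membered aurone. The three oxygens of ring A have to end up different: O1 in the ring, O5 as a free phenol hydrogen-bonded to C4=O, and O7 as a methyl ether. With eight oxygens on twenty carbons both benzene rings are very electron-rich, so electrophilic halogenation and oxidation are real risks. The ortho methyl ethers (2'-OMe next to the inter-ring bond) are the first to be lost to strong Lewis acids, and enolate chemistry on such hindered polyoxygenated aryl ketones is slow. The feature that opens the chosen route is that C4 is bonded to C4a, which lies between the two oxygen-bearing carbons C5 and C8a. A one-carbon dipole placed there is flanked by two ortho substituents, the pattern that makes an aryl nitrile oxide persistent, and with two identical protected phenols either oxygen can later become O1. C3 and C2 can then be supplied by a terminal alkyne on ring B.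

## Retrosynthesis

Ring C is opened first at O1–C2, and C4=O is traced back to a carbon bearing nitrogen, which leads to the β-amino enone 13 with both ring A phenols masked as MOM ethers. Cutting C4–C4a instead would call for Friedel–Crafts acylation of a free triphenol, and cutting C2–C1' would still leave the chromone to be made. The O1–C2 closure is the ordinary flavone end-game and needs only protic acid. Compound 13 is acyclic and, apart from the acetals, carries only ethers. The forward reaction must remove two acetals, hydrolyse the vinylogous amide and cyclodehydrate in one acid treatment that leaves five methyl ethers alone. Because the two masked phenols are equivalent, it does not matter which one closes.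

The N–H and C=O ends of 13 are rejoined as an N–O bond, giving the 3,5-diarylisoxazole 12. Against carrying a diketone-level intermediate made by enolate acylation, the isoxazole is neutral, non-enolisable and stable to chromatography, and it fixes the order of the atoms: nitrogen marks C4 and oxygen marks C2. The forward step needs a two-electron reductant that is selective for the N–O bond.

The isoxazole is cut across its C3–C4 and C5–O bonds into nitrile oxide 7 and terminal alkyne 11. In flavone numbering this makes the C3–C4 bond, which is kept, and a C2–O bond that holds C2 at the ketone oxidation level until the last step. This is the strategic cut: it is convergent, atom-economic, free of base and Lewis acid, and divides the molecule into a ring A half and a ring B half of similar size. The forward reaction needs the dipole to add faster than it dimerises or rearranges, and needs the 3,5-orientation.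

Nitrile oxide 7 is traced through the E aldoxime 6 to aldehyde 5. The C=N–O unit is set up by condensation and then dehydrogenated. The forward oxidation must not halogenate or oxidise the activated ring.

The formyl carbon of 5 is removed to give the bis-MOM ether 2, made from commercial 5-methoxyresorcinol 1. The forward reaction is a directed metalation between the two acetal oxygens (aryllithium 3) followed by a formamide quench (aminoalkoxide 4). MOM is chosen over benzyl, whose hydrogenolysis would also break the N–O bond, and over methyl, which would need a selective demethylation. It directs the lithiation and is removed by the acid of the final step.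

Alkyne 11 is traced to aldehyde 10 by one-carbon homologation, and 10 to 1,2,3,4-tetramethoxybenzene 8 by formylation through iminium salt 9. The two free positions of 8 are equivalent, so the formylation has no regiochemical issue, and ring B arrives with all four methyl ethers in place.

## Roads not taken

Alternative 1: Ring C is cut at C4–C4a and O1–C2, leading to phloroglucinol A3 and ethyl 3-oxo-3-(2,3,4,5-tetramethoxyphenyl)propanoate A2.
- Forward step: the two are fused without solvent at about 250 °C. C-acylation and cyclodehydration give 5,7-dihydroxy-2-(2,3,4,5-tetramethoxyphenyl)chromen-4-one A1, and a final mono-O-methylation at the non-chelated 7-OH would give 14.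
- Merits: this is the shortest road, about four operations from ring B material against nine in the chosen plan. It needs no protecting groups, and the symmetric triphenol removes any ring A regiochemistry.
- Weak points: the key step is a pyrolysis. Closure to a coumarin-type isomer, decarboxylative breakdown of A2 and charring of a free triphenol all compete, and the ortho-methoxy aroyl group of A2 is a hindered acylating agent.
- Comparison: in step count this alternative is clearly better. The chosen plan sets against it that every bond is made below 100 °C under neutral or mildly acidic conditions, that the constitution of ring C is fixed by the isoxazole and not by a thermal partition between two closure modes, and that no late selective methylation is needed.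

Alternative 2: Ring C is cut at C2=C3.
- Forward step: the acylphosphorane 3-(benzyloxy)-5-methoxy-2-[2-(triphenylphosphoranylidene)acetyl]phenyl 2,3,4,5-tetramethoxybenzoate A5 is heated. It undergoes an intramolecular Wittig reaction on its own ester carbonyl to give 5-(benzyloxy)-7-methoxy-2-(2,3,4,5-tetramethoxyphenyl)chromen-4-one A4, and debenzylation would give 14.
- Merits: the closure is neutral and unambiguous in constitution, ring B enters as a simple acid derivative, and every intermediate is bench-stable with no reactive dipole to handle. In that last respect it is better than the chosen plan.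
- Weak points: ring A must first be differentiated three ways, as in 1-[2-(benzyloxy)-6-hydroxy-4-methoxyphenyl]ethanone A6. Bromination of the acetyl group of the aroylated ketone competes with bromination of the activated ring. The ester carbonyl that must be olefinated is electron-rich and flanked by an ortho methoxy group. A debenzylation is added at the end.
- Comparison: the length is similar, about eight steps. The chosen plan sets against the stability advantage that its ring A precursor needs only one symmetric double protection, and that its dipole is of the doubly ortho-substituted, persistent kind.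

Alternative 3: Ring B is built last by cutting three of its C–C bonds.
- Forward step: the alkenyl carbene complex (CO)5Cr=C(OMe)C(OMe)=CH(OMe) A9 would react with 5-(benzyloxy)-2-ethynyl-7-methoxychromen-4-one A8 and one carbonyl ligand in a Dötz benzannulation. The product is 5-(benzyloxy)-2-(2-hydroxy-3,4,5-trimethoxyphenyl)-7-methoxychromen-4-one A7, which still needs 2'-O-methylation and debenzylation to reach 14.
- Merits: the substitution pattern of ring B is assembled with inherent regiocontrol, and the route would be flexible for ring B analogues.
- Weak points: A9 is a donor-rich tri-alkoxy carbene complex that needs its own synthesis and should be slow to lose a carbonyl ligand. A8 is a cross-conjugated acceptor that can react at C2 with nucleophiles. Chromium is used stoichiometrically. Two further steps follow the key step.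
- Comparison: this road builds a benzene ring that the chosen plan buys as 8. It is longer and less certain, and its only advantage is analogue flexibility, which is not needed for a single target.

Key step: step 7

Assumption: arene 8 is taken as purchasable, and nitrile oxide 7 is expected to be an isolable solid that can be kept cold, like other 2,6-dialkoxybenzonitrile oxides.

## Route

Step 1
Reactants: 1 5-methoxyresorcinol (5-methoxybenzene-1,3-diol)
Product: 2 1-methoxy-3,5-bis(methoxymethoxy)benzene
Conditions: MOMCl (2.5 equiv), i-Pr2NEt, CH2Cl2, 0 °C to rt
Reagents that add atoms: chloromethyl methyl ether (MOMCl), COCCl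
Why: Williamson-type acetal protection of two free, non-chelated phenols under amine base; the MOM groups direct the next metalation and are removed by the acid of the last step.

Step 2
Reactants: 2 1-methoxy-3,5-bis(methoxymethoxy)benzene
Product: 5 4-methoxy-2,6-bis(methoxymethoxy)benzaldehyde, via aryllithium 3 (not isolated), via lithium aminoalkoxide 4 (not isolated)
Conditions: n-BuLi, TMEDA, THF, 0 °C; DMF, 0 °C to rt; then H2O
Reagents that add atoms: N,N-dimethylformamide (DMF), CN(C)C=O
Why: Directed ortho-metalation; the carbon between the two MOM ethers should be deprotonated preferentially because lithium is chelated there by both acetal groups, which direct more strongly than the methyl ether. The aryllithium is formylated by DMF, and the aldehyde is released from the aminoalkoxide only on aqueous work-up, so a second addition cannot occur.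

Step 3
Reactants: 5 4-methoxy-2,6-bis(methoxymethoxy)benzaldehyde
Product: 6 (E)-4-methoxy-2,6-bis(methoxymethoxy)benzaldehyde oxime
Conditions: NH2OH·HCl, NaOAc, EtOH–H2O, 50 °C
Reagents that add atoms: hydroxylamine hydrochloride, Cl.NO
Why: Oxime condensation under acetate buffering, too weakly acidic to cleave the MOM acetals; the E isomer is the thermodynamically favoured form of an aryl aldoxime.

Step 4
Reactants: 6 (E)-4-methoxy-2,6-bis(methoxymethoxy)benzaldehyde oxime
Product: 7 4-methoxy-2,6-bis(methoxymethoxy)benzonitrile oxide
Conditions: PhI(OAc)2 (1.1 equiv), CF3CO2H (cat.), MeOH, 0 °C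
Reagents that add atoms: none
Why: Oxidative dehydrogenation of an aldoxime to the nitrile oxide by a hypervalent iodine reagent (ligand exchange at iodine, then loss of PhI and AcOH). A halogen-free oxidant is chosen so that the triply activated ring A carbons are not halogenated, and the two ortho MOM ethers should make the dipole persistent enough to isolate cold.

Step 5
Reactants: 8 1,2,3,4-tetramethoxybenzene
Product: 10 2,3,4,5-tetramethoxybenzaldehyde, via iminium salt 9 (not isolated)
Conditions: POCl3, DMF, 0 to 80 °C; then H2O
Reagents that add atoms: N,N-dimethylformamide (DMF), CN(C)C=O; water, O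
Why: Vilsmeier–Haack formylation; the two free positions of 8 are equivalent and each is activated by an ortho and a para methoxy group, so a single aldehyde is expected after hydrolysis of the iminium salt.

Step 6
Reactants: 10 2,3,4,5-tetramethoxybenzaldehyde
Product: 11 1-ethynyl-2,3,4,5-tetramethoxybenzene
Conditions: dimethyl (1-diazo-2-oxopropyl)phosphonate, K2CO3, MeOH, rt
Reagents that add atoms: dimethyl (1-diazo-2-oxopropyl)phosphonate, CC(=O)C(=[N+]=[N-])P(=O)(OC)OC
Why: Ohira–Bestmann (Seyferth–Gilbert) homologation; the diazomethylphosphonate anion formed by methanolysis olefinates the aldehyde, and the diazoalkene loses N2 with a 1,2-hydrogen shift to give the terminal alkyne. The mild carbonate conditions suit a non-enolisable, electron-rich aldehyde.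

Step 7
Reactants: 7 4-methoxy-2,6-bis(methoxymethoxy)benzonitrile oxide; 11 1-ethynyl-2,3,4,5-tetramethoxybenzene
Product: 12 3-[4-methoxy-2,6-bis(methoxymethoxy)phenyl]-5-(2,3,4,5-tetramethoxyphenyl)isoxazole
Conditions: PhMe, 80 °C (11 in 1.3-fold excess)
Reagents that add atoms: none
Why: Concerted, thermally allowed (3+2) Huisgen cycloaddition of the nitrile oxide of 7 across the C≡C bond of 11; the dipole carbon (future C4) bonds to the terminal alkyne carbon (future C3) and the dipole oxygen to the aryl-bearing carbon (future C2). The closest known reaction is the addition of persistent 2,6-disubstituted benzonitrile oxides to terminal arylacetylenes, which gives 3,5-diarylisoxazoles. The one new ring, the five-membered isoxazole, is closed intermolecularly by the cycloaddition itself, both σ bonds forming in one suprafacial event, so no separate cyclisation mode is involved. No stereocentre is created. The step needs regioselectivity (3,5- over 3,4-diaryl) and chemoselectivity (addition over dimerisation to the furoxan or rearrangement to the isocyanate). The first is secured by the terminal alkyne: the bulky carbon end of the dipole goes to the unsubstituted carbon, in line with the larger frontier-orbital coefficient there. The second is secured by the two ortho MOM ethers, which block the approach of a second dipole, and by keeping the temperature at 80 °C, below that at which hindered nitrile oxides isomerise. All other groups are ethers or acetals and are inert under neutral thermal conditions.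

Step 8
Reactants: 12 3-[4-methoxy-2,6-bis(methoxymethoxy)phenyl]-5-(2,3,4,5-tetramethoxyphenyl)isoxazole
Product: 13 (Z)-3-amino-3-[4-methoxy-2,6-bis(methoxymethoxy)phenyl]-1-(2,3,4,5-tetramethoxyphenyl)prop-2-en-1-one
Conditions: Mo(CO)6, MeCN–H2O, 85 °C
Reagents that add atoms: none
Why: Mo(CO)6-mediated reductive cleavage of the isoxazole N–O bond (coordination at nitrogen, N–O scission, hydrolysis of the metal-bound nitrogen by water) should give the β-amino enone, held in the Z form by an N–H···O=C hydrogen bond. Aryl ethers and acetals are untouched under these neutral conditions.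

Step 9
Reactants: 13 (Z)-3-amino-3-[4-methoxy-2,6-bis(methoxymethoxy)phenyl]-1-(2,3,4,5-tetramethoxyphenyl)prop-2-en-1-one
Product: 14 5-hydroxy-7-methoxy-2-(2,3,4,5-tetramethoxyphenyl)chromen-4-one
Conditions: 3 M aq HCl, MeOH, 65 °C
Reagents that add atoms: water, O
Why: One acid treatment combines three known reactions: acetal cleavage of both MOM ethers, hydrolysis of the vinylogous amide at the nitrogen-bearing carbon (which becomes C4=O), and 6-exo-trig addition of a freed phenol to the ring B ketone followed by dehydration, the cyclodehydration of the classical diketone route to flavones. The two phenols are equivalent, so only one flavone can form, and the other phenol remains as the chelated 5-OH.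

## Compound list

1 | 5-methoxyresorcinol (5-methoxybenzene-1,3-diol) | COc1cc(O)cc(O)c1 | starting material
2 | 1-methoxy-3,5-bis(methoxymethoxy)benzene | COCOc1cc(OC)cc(OCOC)c1 | intermediate
3 | [4-methoxy-2,6-bis(methoxymethoxy)phenyl]lithium | [Li]c1c(OCOC)cc(OC)cc1OCOC | intermediate (not isolated)
4 | lithium (dimethylamino)[4-methoxy-2,6-bis(methoxymethoxy)phenyl]methanolate (racemic) | [Li+].[O-]C(N(C)C)c1c(OCOC)cc(OC)cc1OCOC | intermediate (not isolated)
5 | 4-methoxy-2,6-bis(methoxymethoxy)benzaldehyde | COCOc1cc(OC)cc(OCOC)c1C=O | intermediate
6 | (E)-4-methoxy-2,6-bis(methoxymethoxy)benzaldehyde oxime | COCOc1cc(OC)cc(OCOC)c1/C=N/O | intermediate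
7 | 4-methoxy-2,6-bis(methoxymethoxy)benzonitrile oxide | COCOc1cc(OC)cc(OCOC)c1C#[N+][O-] | intermediate
8 | 1,2,3,4-tetramethoxybenzene | COc1ccc(OC)c(OC)c1OC | starting material
9 | N,N-dimethyl-1-(2,3,4,5-tetramethoxyphenyl)methaniminium chloride | C[N+](C)=Cc1cc(OC)c(OC)c(OC)c1OC.[Cl-] | intermediate (not isolated)
10 | 2,3,4,5-tetramethoxybenzaldehyde | O=Cc1cc(OC)c(OC)c(OC)c1OC | intermediate
11 | 1-ethynyl-2,3,4,5-tetramethoxybenzene | C#Cc1cc(OC)c(OC)c(OC)c1OC | intermediate
12 | 3-[4-methoxy-2,6-bis(methoxymethoxy)phenyl]-5-(2,3,4,5-tetramethoxyphenyl)isoxazole | COCOc1cc(OC)cc(OCOC)c1-c1cc(-c2cc(OC)c(OC)c(OC)c2OC)on1 | intermediate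
13 | (Z)-3-amino-3-[4-methoxy-2,6-bis(methoxymethoxy)phenyl]-1-(2,3,4,5-tetramethoxyphenyl)prop-2-en-1-one | COCOc1cc(OC)cc(OCOC)c1/C(N)=C/C(=O)c1cc(OC)c(OC)c(OC)c1OC | intermediate
14 | 5-hydroxy-7-methoxy-2-(2,3,4,5-tetramethoxyphenyl)chromen-4-one | COc1cc(O)c2c(=O)cc(-c3cc(OC)c(OC)c(OC)c3OC)oc2c1 | target

## Step count and least certain steps

Total: 9 steps. Longest linear sequence: 7 steps (steps 1–4 and 7–9, from 1). The ring B branch is 2 steps (steps 5 and 6).

**Step 7 (key step).** The most likely failure is a slow bimolecular addition: the dipole is shielded by two ortho substituents and the aryl alkyne is electron-rich and only moderately reactive. Rearrangement of the nitrile oxide to the isocyanate, or its slow dimerisation, could then compete at the temperature needed. Some erosion of the 3,5-orientation is a lesser concern.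
- The fallback sets out from 11, still uses 7, and returns to the route at 12. It replaces the alkyne with a far more electron-rich dipolarophile of the same orientation.
- Alkyne 11 would be hydrated (HCO2H, 100 °C) to 1-(2,3,4,5-tetramethoxyphenyl)ethanone F1.
- F1 would be condensed with pyrrolidine (TsOH cat., PhMe, water removal) to the enamine 1-[1-(2,3,4,5-tetramethoxyphenyl)ethenyl]pyrrolidine F2.
- F2 should take up 7 at room temperature, with the dipole oxygen bonding to the amine-bearing carbon. This gives racemic 3-[4-methoxy-2,6-bis(methoxymethoxy)phenyl]-5-(pyrrolidin-1-yl)-5-(2,3,4,5-tetramethoxyphenyl)-4,5-dihydroisoxazole F3.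
- Brief warming with AcOH should eliminate pyrrolidine and aromatise F3 to 12.

**Step 4.** The oxidant may attack the very electron-rich ring A or cleave the oxime back to the aldehyde. Methanol may add to the dipole before isolation, and the catalytic acid may remove a MOM group.
- The fallback sets out from 5 and 11 and returns to the route at 14. It avoids the dipole by carrying C4 at the aldehyde oxidation level.
- Alkyne 11 would be deprotonated with n-BuLi (THF, −78 °C) and added to 5, giving racemic 1-[4-methoxy-2,6-bis(methoxymethoxy)phenyl]-3-(2,3,4,5-tetramethoxyphenyl)prop-2-yn-1-ol F4.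
- Oxidation with MnO2 (CH2Cl2, rt) would give the ynone 1-[4-methoxy-2,6-bis(methoxymethoxy)phenyl]-3-(2,3,4,5-tetramethoxyphenyl)prop-2-yn-1-one F5.
- Conjugate addition of Et2NH (EtOH, rt) would give (E)-3-(diethylamino)-1-[4-methoxy-2,6-bis(methoxymethoxy)phenyl]-3-(2,3,4,5-tetramethoxyphenyl)prop-2-en-1-one F6. This step blocks the five-membered aurone closure open to a free ortho-hydroxyaryl ynone.
- Treatment with 3 M HCl in MeOH at 65 °C would remove the MOM groups and close ring C by addition–elimination at the amine-bearing carbon, giving 14.

**Step 2.** The base may deprotonate a carbon flanked by one MOM ether and the methyl ether, of which there are two, instead of the single carbon between the two MOM ethers. After formylation this would give a regioisomeric aldehyde that leads to the wrong 5,7-pattern.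
- The fallback sets out from 1 and returns to the route at 5. It uses stronger directing groups.
- Compound 1 would be converted (ClCONEt2, NaH, THF) into 5-methoxy-1,3-phenylene bis(N,N-diethylcarbamate) F7.
- Metalation with s-BuLi/TMEDA (THF, −78 °C) should go between the two carbamates, the strongest oxygen-based directors, and a DMF quench would give 2-formyl-5-methoxy-1,3-phenylene bis(N,N-diethylcarbamate) F8.
- Hydrolysis (NaOH, aq EtOH, reflux) would give 2,6-dihydroxy-4-methoxybenzaldehyde F9.
- Double protection (MOMCl, NaH, DMF) would return 5.

**Step 8.** N–O cleavage may be incomplete because the two ortho MOM ethers hinder coordination of zerovalent molybdenum to the isoxazole nitrogen. Prolonged heating in wet MeCN could then hydrolyse and partly fragment the enaminone.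
- The fallback sets out from 12 and returns to the route at 14. It changes the order of events and the type of reductant.
- The MOM groups would be removed first (HCl, MeOH, 50 °C), giving 5-methoxy-2-[5-(2,3,4,5-tetramethoxyphenyl)isoxazol-3-yl]benzene-1,3-diol F10, a less hindered substrate.
- Hydrogenolysis of the N–O bond (H2, Pd/C, EtOH, rt) would give (Z)-3-amino-3-(2,6-dihydroxy-4-methoxyphenyl)-1-(2,3,4,5-tetramethoxyphenyl)prop-2-en-1-one F11.
- Warming F11 with 3 M aq HCl in MeOH would close it to 14.

## Further compounds

F1 | step 7 | 1-(2,3,4,5-tetramethoxyphenyl)ethanone | CC(=O)c1cc(OC)c(OC)c(OC)c1OC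
F2 | step 7 | 1-[1-(2,3,4,5-tetramethoxyphenyl)ethenyl]pyrrolidine | C=C(N1CCCC1)c1cc(OC)c(OC)c(OC)c1OC
F3 | step 7 | 3-[4-methoxy-2,6-bis(methoxymethoxy)phenyl]-5-(pyrrolidin-1-yl)-5-(2,3,4,5-tetramethoxyphenyl)-4,5-dihydroisoxazole (racemic) | COCOc1cc(OC)cc(OCOC)c1C1=NOC(N2CCCC2)(c2cc(OC)c(OC)c(OC)c2OC)C1
F4 | step 4 | 1-[4-methoxy-2,6-bis(methoxymethoxy)phenyl]-3-(2,3,4,5-tetramethoxyphenyl)prop-2-yn-1-ol (racemic) | COCOc1cc(OC)cc(OCOC)c1C(O)C#Cc1cc(OC)c(OC)c(OC)c1OC
F5 | step 4 | 1-[4-methoxy-2,6-bis(methoxymethoxy)phenyl]-3-(2,3,4,5-tetramethoxyphenyl)prop-2-yn-1-one | COCOc1cc(OC)cc(OCOC)c1C(=O)C#Cc1cc(OC)c(OC)c(OC)c1OC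
F6 | step 4 | (E)-3-(diethylamino)-1-[4-methoxy-2,6-bis(methoxymethoxy)phenyl]-3-(2,3,4,5-tetramethoxyphenyl)prop-2-en-1-one | CCN(CC)/C(=C/C(=O)c1c(OCOC)cc(OC)cc1OCOC)c1cc(OC)c(OC)c(OC)c1OC
F7 | step 2 | 5-methoxy-1,3-phenylene bis(N,N-diethylcarbamate) | CCN(CC)C(=O)Oc1cc(OC)cc(OC(=O)N(CC)CC)c1
F8 | step 2 | 2-formyl-5-methoxy-1,3-phenylene bis(N,N-diethylcarbamate) | CCN(CC)C(=O)Oc1cc(OC)cc(OC(=O)N(CC)CC)c1C=O
F9 | step 2 | 2,6-dihydroxy-4-methoxybenzaldehyde | COc1cc(O)c(C=O)c(O)c1
F10 | step 8 | 5-methoxy-2-[5-(2,3,4,5-tetramethoxyphenyl)isoxazol-3-yl]benzene-1,3-diol | COc1cc(O)c(-c2cc(-c3cc(OC)c(OC)c(OC)c3OC)on2)c(O)c1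
F11 | step 8 | (Z)-3-amino-3-(2,6-dihydroxy-4-methoxyphenyl)-1-(2,3,4,5-tetramethoxyphenyl)prop-2-en-1-one | COc1cc(O)c(/C(N)=C/C(=O)c2cc(OC)c(OC)c(OC)c2OC)c(O)c1
A1 | alternative 1 | 5,7-dihydroxy-2-(2,3,4,5-tetramethoxyphenyl)chromen-4-one | Oc1cc(O)c2c(=O)cc(-c3cc(OC)c(OC)c(OC)c3OC)oc2c1
A2 | alternative 1 | ethyl 3-oxo-3-(2,3,4,5-tetramethoxyphenyl)propanoate | CCOC(=O)CC(=O)c1cc(OC)c(OC)c(OC)c1OC
A3 | alternative 1 | phloroglucinol (benzene-1,3,5-triol) | Oc1cc(O)cc(O)c1
A4 | alternative 2 | 5-(benzyloxy)-7-methoxy-2-(2,3,4,5-tetramethoxyphenyl)chromen-4-one | COc1cc(OCc2ccccc2)c2c(=O)cc(-c3cc(OC)c(OC)c(OC)c3OC)oc2c1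
A5 | alternative 2 | 3-(benzyloxy)-5-methoxy-2-[2-(triphenylphosphoranylidene)acetyl]phenyl 2,3,4,5-tetramethoxybenzoate | COc1cc(OCc2ccccc2)c(C(=O)C=P(c2ccccc2)(c2ccccc2)c2ccccc2)c(OC(=O)c2cc(OC)c(OC)c(OC)c2OC)c1
A6 | alternative 2 | 1-[2-(benzyloxy)-6-hydroxy-4-methoxyphenyl]ethanone | CC(=O)c1c(O)cc(OC)cc1OCc1ccccc1
A7 | alternative 3 | 5-(benzyloxy)-2-(2-hydroxy-3,4,5-trimethoxyphenyl)-7-methoxychromen-4-one | COc1cc(OCc2ccccc2)c2c(=O)cc(-c3cc(OC)c(OC)c(OC)c3O)oc2c1
A8 | alternative 3 | 5-(benzyloxy)-2-ethynyl-7-methoxychromen-4-one | C#Cc1cc(=O)c2c(OCc3ccccc3)cc(OC)cc2o1
A9 | alternative 3 | pentacarbonyl(1,2,3-trimethoxyprop-2-en-1-ylidene)chromium, (CO)5Cr=C(OMe)C(OMe)=CH(OMe), alkene geometry left open | COC=C(OC)C(OC)=[Cr](=C=O)(=C=O)(=C=O)(=C=O)=C=O
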